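**Retrosynthetic overview**
1. Target 14 ⇐ 13 (MOM removal) ⇐ 12 (cross-metathesis, allyl → prenyl) ⇐ 10 (Claisen shift of an allyl group from O5 to C6, the only open ortho position of O5) ⇐ 9.
2. 9 ⇐ 5 + 6: a formal [3+3] annulation makes the C3'–CH bond and the O4'–CMe2 bond of the 2H-pyran (ring D) in one operation, by ortho C-alkylation, loss of ethanol to an ortho-quinone methide and oxa-6π electrocyclisation.
3. Enabling feature: the free phenol O4'–H of ring B with its vacant ortho carbon C3' (para position occupied by C3; C3' and C5' equivalent), beside a silenced ring A (O7 as MOM ether, O5–H hydrogen-bonded to C4=O). This unit becomes the 1-oxatriene O4'=C4'–C3'=CH–CH=CMe2.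
4. 5 ⇐ genistein 4 (selective protection of O7) ⇐ 1 + 2 + DMF (one-pot C-acylation and formylative closure of the pyranone).
5. Ring order: rings A and B are bought, pyranone ring C is closed in step 1, pyran ring D in step 3; the C6 side chain is completed last.

Key step: step 3

Remark: the target has no stereocentre (its pyran alkene is ring-locked cis and the prenyl alkene carries two identical methyl groups); atom numbers follow the isoflavone convention (ring A C5–C8, pyranone ring C O1–C4, ring B C1'–C6', and the 2H-pyran fused to ring B is ring D).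

**Step 1**
Reactants: 1 phloroglucinol; 2 4-hydroxyphenylacetic acid
Product: 4 genistein (5,7-dihydroxy-3-(4-hydroxyphenyl)-4H-chromen-4-one), via deoxybenzoin 3 (not isolated)
Conditions: BF3·OEt2, 85 °C; then DMF, MeSO2Cl, 70 °C (one pot)
Reagents that add atoms: N,N-dimethylformamide, CN(C)C=O (supplies C2 and its hydrogen)
Why: BF3-promoted Friedel–Crafts (Houben–Hoesch-type) C-acylation of the symmetric, electron-rich ring of 1 by 2 should give deoxybenzoin 3, whose activated methylene then condenses with the Vilsmeier-type reagent made from DMF and MeSO2Cl and closes onto an ortho hydroxyl with loss of dimethylamine (one-pot deoxybenzoin isoflavone synthesis), no stereocentre being formed.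

**Step 2**
Reactants: 4 genistein
Product: 5 7-O-MOM-genistein (5-hydroxy-3-(4-hydroxyphenyl)-7-(methoxymethoxy)-4H-chromen-4-one)
Conditions: KOt-Bu (1.0 equiv), DMF, 0 °C; MOMCl (1.0 equiv), 0 °C to rt
Reagents that add atoms: chloromethyl methyl ether (MOMCl), COCCl
Why: Williamson-type O-alkylation of the monophenoxide, in which one equivalent of base should deprotonate only the most acidic 7-OH (a vinylogous acid through C4=O) while 4'-OH is less acidic and 5-OH is held in the hydrogen bond to C4=O, so that the MOM group should enter at O7.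

**Step 3**
Reactants: 5 7-O-MOM-genistein; 6 1,1-diethoxy-3-methylbut-2-ene (3-methyl-2-butenal diethyl acetal)
Product: 9 7-O-MOM-isoderrone (3-(2,2-dimethyl-2H-chromen-6-yl)-5-hydroxy-7-(methoxymethoxy)-4H-chromen-4-one), via ortho-(1-ethoxyprenyl)phenol 7 (not isolated), via ortho-quinone methide 8 (not isolated)
Conditions: 3-picoline (0.5 equiv), p-xylene, 140 °C, EtOH distilled off
Reagents that add atoms: none
Why: Phenol–acetal exchange should give the aryl ethyl mixed acetal of O4', whose ionisation to a phenoxide/ethoxyallyl oxocarbenium ion pair and recombination at the ortho carbon C3' forms the C3'–CH bond (7); picoline-assisted 1,4-elimination of ethanol then gives ortho-quinone methide 8, the 1-oxatriene O4'=C4'–C3'=CH–CH=CMe2, which closes thermally to the 2H-pyran and forms the O4'–CMe2 bond. The closest known reaction type is the pyridine- or picoline-mediated chromenylation of phenols, para-acceptor-substituted ones included, with 3-methyl-2-butenal or its acetals (formal [3+3] annulation, Knoevenagel-type condensation followed by oxa-6π electrocyclisation). Ring D is closed by a disrotatory six-electron electrocyclisation of the oxatriene, a pericyclic six-membered closure driven by the return of aromaticity to ring B. No stereocentre survives: the benzylic centre of 7 is racemic and is erased in 8, the new sp3 ring carbon bears two identical methyl groups, and only the Z isomer of 8 can cyclise while the E isomer can return through reversible ethanol addition. The step needs chemoselectivity for O4'–H and C3' over ring A, secured because O7 is capped as the MOM ether, O5–H is locked in the hydrogen bond to C4=O and ring A is deactivated by the pyranone carbonyl, and it needs no site selectivity within ring B because the para position carries C3 and C3' and C5' are equivalent. Bonding at the acetal carbon instead of the CMe2 terminus should follow from sterics and from the fact that only this adduct is drained irreversibly by the electrocyclisation.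

**Step 4**
Reactants: 9 7-O-MOM-isoderrone
Product: 10 5-O-allyl ether (3-(2,2-dimethyl-2H-chromen-6-yl)-7-(methoxymethoxy)-5-(prop-2-en-1-yloxy)-4H-chromen-4-one)
Conditions: allyl bromide, K2CO3, DMF, 60 °C
Reagents that add atoms: allyl bromide, C=CCBr
Why: Williamson O-alkylation, in which the chelated 5-OH is the only remaining acidic site (O7 and O4' are etherified) and should be deprotonated by carbonate in warm DMF and allylated.

**Step 5**
Reactants: 10 5-O-allyl ether
Product: 12 6-allyl-3-(2,2-dimethyl-2H-chromen-6-yl)-5-hydroxy-7-(methoxymethoxy)-4H-chromen-4-one, via ortho-dienone 11 (not isolated)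
Conditions: Eu(fod)3 [tris(6,6,7,7,8,8,8-heptafluoro-2,2-dimethyloctane-3,5-dionato)europium] (10 mol %), PhCl, 120 °C
Reagents that add atoms: none
Why: Aromatic Claisen ([3,3]-sigmatropic) rearrangement accelerated by chelation of the europium Lewis acid between O5 and the C4 carbonyl oxygen, in which the only ortho position of O5 that bears hydrogen is C6 (the other is the ring-fusion carbon C4a), so that the allyl group should be delivered to C6 to give dienone 11, whose fast tautomerisation to the hydrogen-bonded phenol should outrun a Cope shift to C8 and erases its transient stereocentre.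

**Step 6**
Reactants: 12 6-allyl compound
Product: 13 7-O-MOM-isochandalone (3-(2,2-dimethyl-2H-chromen-6-yl)-5-hydroxy-7-(methoxymethoxy)-6-(3-methylbut-2-en-1-yl)-4H-chromen-4-one)
Conditions: second-generation Grubbs catalyst RuCl2(=CHPh)(PCy3)(H2IMes) (5 mol %), 2-methyl-2-butene (excess), CH2Cl2, 40 °C
Reagents that add atoms: 2-methyl-2-butene, CC=C(C)C
Why: Olefin cross-metathesis of the terminal allyl alkene with excess 2-methyl-2-butene should exchange the CH2 terminus for the isopropylidene group with loss of propene, the trisubstituted prenyl product and the ring-bound cis alkene of the chromene next to its quaternary carbon being poor substrates for the catalyst.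

**Step 7**
Reactants: 13 7-O-MOM-isochandalone
Product: 14 isochandalone (3-(2,2-dimethyl-2H-chromen-6-yl)-5,7-dihydroxy-6-(3-methylbut-2-en-1-yl)-4H-chromen-4-one)
Conditions: HCl (3 M aq.), MeOH, 40 °C
Reagents that add atoms: none
Why: Acid-catalysed methanolysis of the aryl methoxymethyl acetal (MOM ether cleavage) under dilute, mild conditions should free the 7-OH while the prenyl group and the chromene stay intact, no stereocentre being involved.

**Compound list**
1 | phloroglucinol (benzene-1,3,5-triol) | Oc1cc(O)cc(O)c1 | starting material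
2 | 4-hydroxyphenylacetic acid | OC(=O)Cc1ccc(O)cc1 | starting material
3 | deoxybenzoin, 2-(4-hydroxyphenyl)-1-(2,4,6-trihydroxyphenyl)ethan-1-one | O=C(Cc1ccc(O)cc1)c1c(O)cc(O)cc1O | intermediate (not isolated)
4 | genistein, 5,7-dihydroxy-3-(4-hydroxyphenyl)-4H-chromen-4-one | O=c1c(-c2ccc(O)cc2)coc2cc(O)cc(O)c12 | intermediate
5 | 7-O-MOM-genistein, 5-hydroxy-3-(4-hydroxyphenyl)-7-(methoxymethoxy)-4H-chromen-4-one | O=c1c(-c2ccc(O)cc2)coc2cc(OCOC)cc(O)c12 | intermediate
6 | 1,1-diethoxy-3-methylbut-2-ene (3-methyl-2-butenal diethyl acetal) | CCOC(OCC)C=C(C)C | starting material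
7 | 3-[3-(1-ethoxy-3-methylbut-2-en-1-yl)-4-hydroxyphenyl]-5-hydroxy-7-(methoxymethoxy)-4H-chromen-4-one (racemic) | O=c1c(-c2ccc(O)c(C(OCC)C=C(C)C)c2)coc2cc(OCOC)cc(O)c12 | intermediate (not isolated)
8 | ortho-quinone methide, 5-hydroxy-7-(methoxymethoxy)-3-[(3Z)-3-(3-methylbut-2-en-1-ylidene)-4-oxocyclohexa-1,5-dien-1-yl]-4H-chromen-4-one | O=c1c(C2=C/C(=C/C=C(C)C)C(=O)C=C2)coc2cc(OCOC)cc(O)c12 | intermediate (not isolated)
9 | 7-O-MOM-isoderrone, 3-(2,2-dimethyl-2H-chromen-6-yl)-5-hydroxy-7-(methoxymethoxy)-4H-chromen-4-one | O=c1c(-c2ccc3c(c2)C=CC(C)(C)O3)coc2cc(OCOC)cc(O)c12 | intermediate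
10 | 3-(2,2-dimethyl-2H-chromen-6-yl)-7-(methoxymethoxy)-5-(prop-2-en-1-yloxy)-4H-chromen-4-one | O=c1c(-c2ccc3c(c2)C=CC(C)(C)O3)coc2cc(OCOC)cc(OCC=C)c12 | intermediate
11 | ortho-dienone, 3-(2,2-dimethyl-2H-chromen-6-yl)-7-(methoxymethoxy)-6-(prop-2-en-1-yl)-4H-chromene-4,5(6H)-dione (racemic) | C=CCC1C(=O)C2=C(C=C1OCOC)OC=C(c1ccc3c(c1)C=CC(C)(C)O3)C2=O | intermediate (not isolated)
12 | 6-allyl-3-(2,2-dimethyl-2H-chromen-6-yl)-5-hydroxy-7-(methoxymethoxy)-4H-chromen-4-one | C=CCc1c(OCOC)cc2occ(-c3ccc4c(c3)C=CC(C)(C)O4)c(=O)c2c1O | intermediate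
13 | 7-O-MOM-isochandalone, 3-(2,2-dimethyl-2H-chromen-6-yl)-5-hydroxy-7-(methoxymethoxy)-6-(3-methylbut-2-en-1-yl)-4H-chromen-4-one | CC(C)=CCc1c(OCOC)cc2occ(-c3ccc4c(c3)C=CC(C)(C)O4)c(=O)c2c1O | intermediate
14 | isochandalone, 3-(2,2-dimethyl-2H-chromen-6-yl)-5,7-dihydroxy-6-(3-methylbut-2-en-1-yl)-4H-chromen-4-one | CC(C)=CCc1c(O)cc2occ(-c3ccc4c(c3)C=CC(C)(C)O4)c(=O)c2c1O | target

**Total step count:** 7. **Longest linear sequence:** 7 steps (1 and 2 to 14).

**Steps most likely to fail**

Step 3. The ortho C-alkylation of the only moderately nucleophilic ring B may be slow, ring A may be C-alkylated at C6 or C8 in competition, and 5 may dissolve poorly in xylene. The fallback keeps the oxa-6π closure but reaches the oxatriene by a sigmatropic route. It sets out from 5, whose O4' is alkylated with 3-chloro-3-methylbut-1-yne (CuCl2·2H2O cat., DBU, MeCN, 0 °C) to give the aryl 1,1-dimethylpropargyl ether F1. Heating F1 in N,N-diethylaniline at 190 °C should bring about propargyl Claisen rearrangement, enolisation, 1,5-hydrogen shift and oxa-6π electrocyclisation, and the sequence comes back to the route at 9.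

Step 5. The allyl group may migrate on from dienone 11 to C8 by a Cope shift (para-Claisen pathway), or the chelating substrate and product may deactivate the Lewis acid so that the rearrangement stalls. The fallback gives up the sigmatropic route and places the prenyl group by halogenation ortho to the chelated 5-OH and cross-coupling, before ring D exists. It sets out from 5, which is silylated at O4' (TBSCl, imidazole, DMF) to the 4'-O-TBS ether F2. Iodination at C6 (benzyltrimethylammonium dichloroiodate, CaCO3, CH2Cl2–MeOH) should give the 6-iodide F3. Stille coupling with tributyl(3-methylbut-2-en-1-yl)stannane (Pd(PPh3)4, DMF, 90 °C) should give the 6-prenyl compound F4, and TBAF in THF should give 7-O-MOM-wighteone F5. Annulation of F5 with 6 under the conditions of step 3 comes back to the route at 13.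

Step 7. During MOM cleavage the acid may induce cyclisation of the prenyl group onto the flanking 5-OH or 7-OH, or addition of methanol or water to the prenyl or chromene alkene. The fallback changes the order of the end-game so that the prenyl group never meets acid. It sets out from 12, whose MOM group is removed first (HCl, MeOH, 40 °C; the monosubstituted allyl alkene is far less prone to protonation) to give the 6-allyl-5,7-diol F6. Cross-metathesis of F6 with 2-methyl-2-butene (second-generation Grubbs catalyst, CH2Cl2, 40 °C) comes back to the route at 14.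

**Further compounds**
F1 | step 3 | 5-hydroxy-7-(methoxymethoxy)-3-{4-[(2-methylbut-3-yn-2-yl)oxy]phenyl}-4H-chromen-4-one | O=c1c(-c2ccc(OC(C)(C)C#C)cc2)coc2cc(OCOC)cc(O)c12
F2 | step 5 | 3-{4-[(tert-butyldimethylsilyl)oxy]phenyl}-5-hydroxy-7-(methoxymethoxy)-4H-chromen-4-one | O=c1c(-c2ccc(O[Si](C)(C)C(C)(C)C)cc2)coc2cc(OCOC)cc(O)c12
F3 | step 5 | 3-{4-[(tert-butyldimethylsilyl)oxy]phenyl}-5-hydroxy-6-iodo-7-(methoxymethoxy)-4H-chromen-4-one | O=c1c(-c2ccc(O[Si](C)(C)C(C)(C)C)cc2)coc2cc(OCOC)c(I)c(O)c12
F4 | step 5 | 3-{4-[(tert-butyldimethylsilyl)oxy]phenyl}-5-hydroxy-7-(methoxymethoxy)-6-(3-methylbut-2-en-1-yl)-4H-chromen-4-one | O=c1c(-c2ccc(O[Si](C)(C)C(C)(C)C)cc2)coc2cc(OCOC)c(CC=C(C)C)c(O)c12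
F5 | step 5 | 7-O-MOM-wighteone, 5-hydroxy-3-(4-hydroxyphenyl)-7-(methoxymethoxy)-6-(3-methylbut-2-en-1-yl)-4H-chromen-4-one | O=c1c(-c2ccc(O)cc2)coc2cc(OCOC)c(CC=C(C)C)c(O)c12
F6 | step 7 | 6-allyl-3-(2,2-dimethyl-2H-chromen-6-yl)-5,7-dihydroxy-4H-chromen-4-one | C=CCc1c(O)cc2occ(-c3ccc4c(c3)C=CC(C)(C)O4)c(=O)c2c1O
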